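## Retrosynthetic overview

1. The hydroxy‑methoxy‑quinone comes from aerobic oxidation of a 2‑alkyl‑4‑methoxyresorcinol at its only free para position; the two phenols are carried as MOM ethers.
2. The Ar–CH2–CH=C(Me) unit comes from Zr‑catalysed carboalumination of a terminal alkyne and Pd‑catalysed coupling of the alkenylalane with a benzylic chloride, which fixes the E‑alkene.
3. The exocyclic methylene comes from a ketone; the but‑3‑ynyl ketone comes from Eschenmoser–Tanabe fragmentation of an epoxy‑octalone.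
4. The octalone comes from 2,6‑dimethylcyclohexanone and methyl vinyl ketone: a chiral‑imine Michael addition sets the quaternary centre, and the aldol/equilibration step sets the secondary methyl trans to it.
5. Ring order: the cyclohexane ring is bought; ring A is annulated onto it (step 3) and opened again (step 5); the quinone ring is made last from a bought arene.

Assumption: 4‑methoxybenzene‑1,3‑diol and 2,6‑dimethylcyclohexanone (cis/trans mixture) are taken as catalogue chemicals.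

## Route

Step 1
Reactants: 1 2,6‑dimethylcyclohexan‑1‑one (cis/trans mixture); 2 (S)‑1‑phenylethan‑1‑amine
Product: 3 (S)‑N‑(2,6‑dimethylcyclohexylidene)‑1‑phenylethan‑1‑amine
Conditions: cat. TsOH, toluene, reflux, Dean–Stark, 24 h
Reagents that add atoms: none
Why: Acid‑catalysed imine condensation driven by azeotropic removal of water; the ring methyl centres need no control here because they are set in steps 2 and 3.

Step 2
Reactants: 3 (S)‑N‑(2,6‑dimethylcyclohexylidene)‑1‑phenylethan‑1‑amine; 4 but‑3‑en‑2‑one (methyl vinyl ketone)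
Product: 6 (2R,6S)‑2,6‑dimethyl‑2‑(3‑oxobutyl)cyclohexan‑1‑one, via Michael adduct imine 5 (not isolated)
Conditions: 4 (1.3 equiv), THF, 40 °C, 3 d; then 20% aq. AcOH, rt, 2 h
Reagents that add atoms: water, O
Why: d'Angelo asymmetric Michael addition, in which the more substituted secondary enamine tautomer of 3 adds to the enone through a compact aza‑ene‑like transition state on the face away from the phenyl group of the auxiliary, setting the quaternary centre as R (typically about 90% ee) before hydrolysis frees the ketone.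

Step 3
Reactants: 6 (2R,6S)‑2,6‑dimethyl‑2‑(3‑oxobutyl)cyclohexan‑1‑one
Product: 9 (4aR,8R)‑4a,8‑dimethyl‑4,4a,5,6,7,8‑hexahydronaphthalen‑2(3H)‑one, via aldol ketol 7 (not isolated), via cis‑dimethyl octalone 8 (not isolated)
Conditions: NaOMe, MeOH, reflux, 12 h
Reagents that add atoms: none
Why: Intramolecular aldol condensation (the ring‑closing half of a Robinson annulation) under equilibrating base, where C8 epimerises through the dienolate to the equatorial methyl trans to the axial angular methyl, which avoids the 1,3‑diaxial methyl/methyl clash and so sets the secondary methyl centre under thermodynamic control.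

Step 4
Reactants: 9 (4aR,8R)‑4a,8‑dimethyl‑4,4a,5,6,7,8‑hexahydronaphthalen‑2(3H)‑one
Product: 10 (4aR,8R)‑1,8a‑epoxy‑4a,8‑dimethyloctahydronaphthalen‑2(1H)‑one (epoxide epimers, used as the mixture)
Conditions: 30% H2O2, 4 M NaOH, MeOH, 0 °C → rt
Reagents that add atoms: hydrogen peroxide, OO
Why: Weitz–Scheffer nucleophilic epoxidation of the enone; the epoxide configuration is irrelevant because both epoxide carbons lose their stereochemistry in step 5, and C8 is no longer acidic once the enone is gone.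

Step 5
Reactants: 10 (4aR,8R)‑1,8a‑epoxy‑4a,8‑dimethyloctahydronaphthalen‑2(1H)‑one
Product: 12 (2R,6R)‑2‑(but‑3‑yn‑1‑yl)‑2,6‑dimethylcyclohexan‑1‑one, via epoxy tosylhydrazone 11 (not isolated)
Conditions: TsNHNH2 (1.05 equiv), AcOH–CH2Cl2 (1:1), −20 °C → rt
Reagents that add atoms: none
Why: Eschenmoser–Tanabe fragmentation, in which the epoxy tosylhydrazone opens to a tertiary alkoxide that cleaves the C1–C8a bond with loss of N2 and sulfinate, giving the ring ketone and the terminal alkyne under weakly acidic conditions that do not epimerise the α‑methyl centre.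

Step 6
Reactants: 12 (2R,6R)‑2‑(but‑3‑yn‑1‑yl)‑2,6‑dimethylcyclohexan‑1‑one
Product: 13 (1R,3R)‑1‑(but‑3‑yn‑1‑yl)‑1,3‑dimethyl‑2‑methylidenecyclohexane
Conditions: Zn, CH2Br2, TiCl4, THF–CH2Cl2, 0 °C → rt
Reagents that add atoms: dibromomethane, BrCBr
Why: Lombardo (Takai‑type) methylenation with a non‑basic geminal dimetallic reagent, chosen so that the hindered ketone is olefinated without enolisation and the trans‑dimethyl relationship is kept.

Step 7
Reactants: 14 4‑methoxybenzene‑1,3‑diol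
Product: 15 1‑methoxy‑2,4‑bis(methoxymethoxy)benzene
Conditions: NaH (2.4 equiv), MOMCl (2.4 equiv), DMF, 0 °C → rt
Reagents that add atoms: chloromethyl methyl ether, COCCl
Why: Williamson‑type O‑alkylation of both phenoxides, giving acetal ethers that also act as ortho‑directing groups for step 8.

Step 8
Reactants: 15 1‑methoxy‑2,4‑bis(methoxymethoxy)benzene
Product: 17 [3‑methoxy‑2,6‑bis(methoxymethoxy)phenyl]methanol, via aryllithium 16 (not isolated)
Conditions: n‑BuLi, THF, 0 °C, 1 h; then (CH2O)n, 0 °C → rt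
Reagents that add atoms: formaldehyde (from paraformaldehyde), C=O
Why: Directed ortho‑metalation at the one position flanked by both OMOM groups, followed by hydroxymethylation of the aryllithium.

Step 9
Reactants: 17 [3‑methoxy‑2,6‑bis(methoxymethoxy)phenyl]methanol
Product: 18 2‑(chloromethyl)‑4‑methoxy‑1,3‑bis(methoxymethoxy)benzene
Conditions: PPh3, NCS, THF, 0 °C → rt; used crude
Reagents that add atoms: N‑chlorosuccinimide, O=C1CCC(=O)N1Cl
Why: Appel‑type chlorination through an alkoxyphosphonium salt under neutral conditions that the MOM acetals tolerate.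

Step 10
Reactants: 13 (1R,3R)‑1‑(but‑3‑yn‑1‑yl)‑1,3‑dimethyl‑2‑methylidenecyclohexane; 18 2‑(chloromethyl)‑4‑methoxy‑1,3‑bis(methoxymethoxy)benzene
Product: 20 2‑{(2E)‑5‑[(1R,3R)‑1,3‑dimethyl‑2‑methylidenecyclohexyl]‑3‑methylpent‑2‑en‑1‑yl}‑4‑methoxy‑1,3‑bis(methoxymethoxy)benzene, via alkenylalane 19 (not isolated)
Conditions: AlMe3 (2.5 equiv), Cp2ZrCl2 (0.25 equiv), CH2Cl2, 0 °C → rt; evaporate volatiles; then 18, Pd(PPh3)4 (5 mol %), THF, rt
Reagents that add atoms: trimethylaluminium, C[Al](C)C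
Why: Negishi zirconium‑catalysed carboalumination adds methyl and aluminium syn across the terminal alkyne (methyl to the internal carbon), and the zerovalent‑palladium Negishi cross‑coupling with the benzylic chloride proceeds with retention, so the trisubstituted alkene is formed as the E isomer.

Step 11
Reactants: 20 2‑{(2E)‑5‑[(1R,3R)‑1,3‑dimethyl‑2‑methylidenecyclohexyl]‑3‑methylpent‑2‑en‑1‑yl}‑4‑methoxy‑1,3‑bis(methoxymethoxy)benzene
Product: 21 2‑{(2E)‑5‑[(1R,3R)‑1,3‑dimethyl‑2‑methylidenecyclohexyl]‑3‑methylpent‑2‑en‑1‑yl}‑4‑methoxybenzene‑1,3‑diol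
Conditions: 2 M aq. HCl–MeOH (1:5), rt, under Ar, degassed
Reagents that add atoms: none
Why: Acid‑catalysed transacetalisation of both MOM ethers to methanol under dilute, room‑temperature conditions of the kind that prenylated phenols survive.

Step 12
Reactants: 21 2‑{(2E)‑5‑[(1R,3R)‑1,3‑dimethyl‑2‑methylidenecyclohexyl]‑3‑methylpent‑2‑en‑1‑yl}‑4‑methoxybenzene‑1,3‑diol
Product: 22 metachromin A, 2‑hydroxy‑5‑methoxy‑3‑{(2E)‑5‑[(1R,3R)‑1,3‑dimethyl‑2‑methylidenecyclohexyl]‑3‑methylpent‑2‑en‑1‑yl}cyclohexa‑2,5‑diene‑1,4‑dione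
Conditions: O2 (1 atm), Co(salen) (C16H14CoN2O2, 10–20 mol %), DMF, rt
Reagents that add atoms: dioxygen, O=O
Why: Aerobic phenol‑to‑para‑quinone oxidation catalysed by the divalent cobalt salen complex, which oxygenates the only unsubstituted position para to a hydroxyl (the one next to the methoxy group), so the second hydroxyl is left as the 2‑hydroxy group of the quinone.

## Compound list

1 | 2,6‑dimethylcyclohexan‑1‑one (cis/trans mixture) | CC1CCCC(C)C1=O | starting material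
2 | (S)‑1‑phenylethan‑1‑amine | C[C@H](N)c1ccccc1 | starting material
3 | (S)‑N‑(2,6‑dimethylcyclohexylidene)‑1‑phenylethan‑1‑amine (ring methyl centres as a mixture) | C[C@H](N=C1C(C)CCCC1C)c1ccccc1 | intermediate
4 | but‑3‑en‑2‑one (methyl vinyl ketone) | C=CC(C)=O | starting material
5 | 4‑[(1R,3S)‑1,3‑dimethyl‑2‑{[(1S)‑1‑phenylethyl]imino}cyclohexyl]butan‑2‑one (Michael adduct imine, not isolated) | C[C@H](N=C1[C@@H](C)CCC[C@]1(C)CCC(C)=O)c1ccccc1 | intermediate
6 | (2R,6S)‑2,6‑dimethyl‑2‑(3‑oxobutyl)cyclohexan‑1‑one | O=C1[C@@H](C)CCC[C@]1(C)CCC(C)=O | intermediate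
7 | (4aR,8S)‑8a‑hydroxy‑4a,8‑dimethyloctahydronaphthalen‑2(1H)‑one (aldol ketol, C8a epimers, not isolated) | O=C1CC2(O)[C@@H](C)CCC[C@]2(C)CC1 | intermediate
8 | (4aR,8S)‑4a,8‑dimethyl‑4,4a,5,6,7,8‑hexahydronaphthalen‑2(3H)‑one (cis‑dimethyl octalone, not isolated) | O=C1C=C2[C@@H](C)CCC[C@]2(C)CC1 | intermediate
9 | (4aR,8R)‑4a,8‑dimethyl‑4,4a,5,6,7,8‑hexahydronaphthalen‑2(3H)‑one | O=C1C=C2[C@H](C)CCC[C@]2(C)CC1 | intermediate
10 | (4aR,8R)‑1,8a‑epoxy‑4a,8‑dimethyloctahydronaphthalen‑2(1H)‑one (epoxide epimers) | O=C1C2OC23[C@H](C)CCC[C@]3(C)CC1 | intermediate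
11 | N'‑[(4aR,8R)‑1,8a‑epoxy‑4a,8‑dimethyloctahydronaphthalen‑2(1H)‑ylidene]‑4‑methylbenzenesulfonohydrazide (not isolated) | Cc1ccc(cc1)S(=O)(=O)NN=C1C2OC23[C@H](C)CCC[C@]3(C)CC1 | intermediate
12 | (2R,6R)‑2‑(but‑3‑yn‑1‑yl)‑2,6‑dimethylcyclohexan‑1‑one | O=C1[C@H](C)CCC[C@]1(C)CCC#C | intermediate
13 | (1R,3R)‑1‑(but‑3‑yn‑1‑yl)‑1,3‑dimethyl‑2‑methylidenecyclohexane | C=C1[C@H](C)CCC[C@]1(C)CCC#C | intermediate
14 | 4‑methoxybenzene‑1,3‑diol | COc1ccc(O)cc1O | starting material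
15 | 1‑methoxy‑2,4‑bis(methoxymethoxy)benzene | COCOc1ccc(OC)c(OCOC)c1 | intermediate
16 | [3‑methoxy‑2,6‑bis(methoxymethoxy)phenyl]lithium (not isolated) | [Li]c1c(OCOC)ccc(OC)c1OCOC | intermediate
17 | [3‑methoxy‑2,6‑bis(methoxymethoxy)phenyl]methanol | COCOc1ccc(OC)c(OCOC)c1CO | intermediate
18 | 2‑(chloromethyl)‑4‑methoxy‑1,3‑bis(methoxymethoxy)benzene | COCOc1ccc(OC)c(OCOC)c1CCl | intermediate
19 | {(1E)‑4‑[(1R,3R)‑1,3‑dimethyl‑2‑methylidenecyclohexyl]‑2‑methylbut‑1‑en‑1‑yl}dimethylalane (not isolated) | C=C1[C@H](C)CCC[C@]1(C)CC/C(C)=C/[Al](C)C | intermediate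
20 | 2‑{(2E)‑5‑[(1R,3R)‑1,3‑dimethyl‑2‑methylidenecyclohexyl]‑3‑methylpent‑2‑en‑1‑yl}‑4‑methoxy‑1,3‑bis(methoxymethoxy)benzene | C=C1[C@H](C)CCC[C@]1(C)CC/C(C)=C/Cc1c(OCOC)ccc(OC)c1OCOC | intermediate
21 | 2‑{(2E)‑5‑[(1R,3R)‑1,3‑dimethyl‑2‑methylidenecyclohexyl]‑3‑methylpent‑2‑en‑1‑yl}‑4‑methoxybenzene‑1,3‑diol | C=C1[C@H](C)CCC[C@]1(C)CC/C(C)=C/Cc1c(O)ccc(OC)c1O | intermediate
22 | metachromin A | C=C1[C@H](C)CCC[C@]1(C)CC/C(C)=C/CC1=C(O)C(=O)C=C(OC)C1=O | target

## Step count and risks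

Total step count: 12. Longest linear sequence: 9 (steps 1–6, then 10–12); the arene branch (steps 7–9) joins at step 10.

Most likely to fail, first: step 6. The ketone of 12 is flanked by a quaternary and a tertiary carbon, so the Zn/CH2Br2/TiCl4 reagent may be too slow, and any enolisation would scramble the methyl centre. The fallback sets out from 12 and comes back at 13. Me3SiCH2Li premixed with CeCl3 (3 equiv, THF, −78 °C; one equivalent is spent on the alkyne C–H) adds to the carbonyl as a small, weakly basic nucleophile. This gives (2R,6R)‑2‑(but‑3‑yn‑1‑yl)‑2,6‑dimethyl‑1‑[(trimethylsilyl)methyl]cyclohexan‑1‑ol F1. KH in THF then triggers the Peterson elimination to 13.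

Most likely to fail, second: step 10. The electron‑rich, doubly ortho‑substituted benzylic chloride 18 may ionise or homocouple in the presence of alanes. The fallback reverses the polarity, sets out from 13 and comes back at 20.
- Carboalumination of 13 as in step 10 gives 19, and n‑BuLi converts it into lithium butyl{(1E)‑4‑[(1R,3R)‑1,3‑dimethyl‑2‑methylidenecyclohexyl]‑2‑methylbut‑1‑en‑1‑yl}dimethylalanate F2.
- Paraformaldehyde traps the alanate as (2E)‑5‑[(1R,3R)‑1,3‑dimethyl‑2‑methylidenecyclohexyl]‑3‑methylpent‑2‑en‑1‑ol F3.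
- CBr4/PPh3 (CH2Cl2, 0 °C) gives (1R,3R)‑1‑[(3E)‑5‑bromo‑3‑methylpent‑3‑en‑1‑yl]‑1,3‑dimethyl‑2‑methylidenecyclohexane F4.
- Aryllithium 16, made from 15 as in step 8 and treated with CuI (0.5 equiv, THF, −78 °C → 0 °C), displaces the allylic bromide of F4 to give 20.

Most likely to fail, third: step 11. Aqueous acid may close the phenol onto the neighbouring trisubstituted alkene (chroman formation) or move the exocyclic double bond. The fallback swaps the acid‑labile MOM groups for fluoride‑labile ones, sets out from 14 and comes back at 21.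
- NaH and 2‑(trimethylsilyl)ethoxymethyl chloride in DMF convert 14 into 1‑methoxy‑2,4‑bis{[2‑(trimethylsilyl)ethoxy]methoxy}benzene F5.
- n‑BuLi in THF gives (3‑methoxy‑2,6‑bis{[2‑(trimethylsilyl)ethoxy]methoxy}phenyl)lithium F6, which paraformaldehyde converts into (3‑methoxy‑2,6‑bis{[2‑(trimethylsilyl)ethoxy]methoxy}phenyl)methanol F7.
- PPh3/NCS gives 2‑(chloromethyl)‑4‑methoxy‑1,3‑bis{[2‑(trimethylsilyl)ethoxy]methoxy}benzene F8.
- Coupling of F8 with alkenylalane 19 (from 13, as in step 10) under Pd(PPh3)4 gives 2‑{(2E)‑5‑[(1R,3R)‑1,3‑dimethyl‑2‑methylidenecyclohexyl]‑3‑methylpent‑2‑en‑1‑yl}‑4‑methoxy‑1,3‑bis{[2‑(trimethylsilyl)ethoxy]methoxy}benzene F9.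
- Bu4NF in THF–DMPU at 60 °C under argon frees both phenols without acid and gives 21.

## Further compounds

F1 | step 6 | (2R,6R)‑2‑(but‑3‑yn‑1‑yl)‑2,6‑dimethyl‑1‑[(trimethylsilyl)methyl]cyclohexan‑1‑ol (C1 epimers) | C[Si](C)(C)CC1(O)[C@H](C)CCC[C@]1(C)CCC#C
F2 | step 10 | lithium butyl{(1E)‑4‑[(1R,3R)‑1,3‑dimethyl‑2‑methylidenecyclohexyl]‑2‑methylbut‑1‑en‑1‑yl}dimethylalanate | [Li+].C=C1[C@H](C)CCC[C@]1(C)CC/C(C)=C/[Al-](C)(C)CCCC
F3 | step 10 | (2E)‑5‑[(1R,3R)‑1,3‑dimethyl‑2‑methylidenecyclohexyl]‑3‑methylpent‑2‑en‑1‑ol | C=C1[C@H](C)CCC[C@]1(C)CC/C(C)=C/CO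
F4 | step 10 | (1R,3R)‑1‑[(3E)‑5‑bromo‑3‑methylpent‑3‑en‑1‑yl]‑1,3‑dimethyl‑2‑methylidenecyclohexane | C=C1[C@H](C)CCC[C@]1(C)CC/C(C)=C/CBr
F5 | step 11 | 1‑methoxy‑2,4‑bis{[2‑(trimethylsilyl)ethoxy]methoxy}benzene | COc1ccc(OCOCC[Si](C)(C)C)cc1OCOCC[Si](C)(C)C
F6 | step 11 | (3‑methoxy‑2,6‑bis{[2‑(trimethylsilyl)ethoxy]methoxy}phenyl)lithium | [Li]c1c(OCOCC[Si](C)(C)C)ccc(OC)c1OCOCC[Si](C)(C)C
F7 | step 11 | (3‑methoxy‑2,6‑bis{[2‑(trimethylsilyl)ethoxy]methoxy}phenyl)methanol | OCc1c(OCOCC[Si](C)(C)C)ccc(OC)c1OCOCC[Si](C)(C)C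
F8 | step 11 | 2‑(chloromethyl)‑4‑methoxy‑1,3‑bis{[2‑(trimethylsilyl)ethoxy]methoxy}benzene | ClCc1c(OCOCC[Si](C)(C)C)ccc(OC)c1OCOCC[Si](C)(C)C
F9 | step 11 | 2‑{(2E)‑5‑[(1R,3R)‑1,3‑dimethyl‑2‑methylidenecyclohexyl]‑3‑methylpent‑2‑en‑1‑yl}‑4‑methoxy‑1,3‑bis{[2‑(trimethylsilyl)ethoxy]methoxy}benzene | C=C1[C@H](C)CCC[C@]1(C)CC/C(C)=C/Cc1c(OCOCC[Si](C)(C)C)ccc(OC)c1OCOCC[Si](C)(C)C
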